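**Assumption:** But-3-yn-2-ol (as a single enantiomer), methyl (R)-lactate, 4-iodo-2-methoxyphenol and 3,4-dimethoxyphenylmagnesium bromide solution are taken as catalogue chemicals. The target is the (2S,3R,4R,5R)-oxolane (2,3-cis, 3,4-trans, 4,5-trans) carrying a (1R,2R)-threo chain on the C-2 aryl and a (1S,2S)-threo chain on the C-5 aryl.

**Retrosynthetic overview**
1. Target 20 ⇐ diketone 19 by one double Felkin–Anh reduction (both threo carbinols at once); 19 ⇐ two lactate-derived aryloxypropanoates (Mitsunobu, inversion) plus two equivalents of an aryl Grignard.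
2. The only ring, the oxolane, is closed last in the core assembly, as in lignan biosynthesis: the C-7 hydroxyl adds to a C-7' p-quinone methide. Here the quinone methide is reached by tautomerizing the 4-hydroxystyrene 11, so C-4 and C-5 are set in the ring closure, relayed from the fixed cis C-2/C-3 pair.
3. 11 ⇐ syn-homopropargylic alcohol 7 (methylalumination, then coupling with 4-iodo-2-methoxyphenol); 7 ⇐ aldehyde 3 + chiral allenylstannane 6.
4. Only the free phenol can form the quinone methide, so the two aryl groups are told apart without protecting groups: chain 1 goes on vanillin at the start, chain 2 on the phenol left after ring closure.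

**Step 1**
Reactants: 1 vanillin; 2 ethyl (S)-lactate
Product: 3 ethyl (2R)-2-(4-formyl-2-methoxyphenoxy)propanoate
Conditions: PPh3, DIAD, THF, 0 °C → rt
Reagents that add atoms: none
Why: Mitsunobu etherification of the acidic phenol with the secondary lactate alcohol is an SN2 process with clean inversion, so the (S)-carbinol becomes the (R)-aryloxy centre of chain 1.

**Step 2**
Reactants: 4 but-3-yn-2-ol
Product: 5 but-3-yn-2-yl methanesulfonate
Conditions: MsCl, Et3N, CH2Cl2, −78 → 0 °C
Reagents that add atoms: methanesulfonyl chloride, CS(=O)(=O)Cl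
Why: O-sulfonylation (mesylation) does not touch the stereocentre and installs the propargylic leaving group.

**Step 3**
Reactants: 5 but-3-yn-2-yl methanesulfonate
Product: 6 tributyl(buta-1,2-dien-1-yl)stannane
Conditions: Bu3SnH, LiN(iPr)2, THF, 0 °C; CuBr·SMe2, −78 °C; then 5, −78 °C
Reagents that add atoms: tributyltin hydride, CCCC[SnH](CCCC)CCCC
Why: Anti SN2' displacement of the propargylic mesylate by the stannylcopper reagent transfers the central chirality of 5 to the allene axis.

**Step 4**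
Reactants: 3 ethyl (2R)-2-(4-formyl-2-methoxyphenoxy)propanoate; 6 tributyl(buta-1,2-dien-1-yl)stannane (enantiomer that delivers the required 1S,2R configuration of 7)
Product: 7 ethyl (2R)-2-{4-[(1S,2R)-1-hydroxy-2-methylbut-3-yn-1-yl]-2-methoxyphenoxy}propanoate
Conditions: BF3·OEt2 (2.2 equiv), CH2Cl2, −78 °C; NaHCO3 quench at −78 °C
Reagents that add atoms: none
Why: BF3-promoted anti-SE2' addition of the chiral allenylstannane (Marshall-type propargylation) goes through an open transition state that favours the syn adduct; the allene axis of the chosen enantiomer fixes the methyl-bearing carbon as R and the syn preference makes the carbinol S, while the ester is inert at −78 °C.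

**Step 5**
Reactants: 7 ethyl (2R)-2-{4-[(1S,2R)-1-hydroxy-2-methylbut-3-yn-1-yl]-2-methoxyphenoxy}propanoate; 8 4-iodo-2-methoxyphenol
Product: 11 ethyl (2R)-2-{4-[(1S,2R,3E)-1-hydroxy-4-(4-hydroxy-3-methoxyphenyl)-2,3-dimethylbut-3-en-1-yl]-2-methoxyphenoxy}propanoate, via aluminium phenoxide 9 (not isolated), via alkenylalane 10 (not isolated)
Conditions: 7, Me3Al (4 equiv), Cp2ZrCl2 (0.2 equiv), H2O (1 equiv), CH2Cl2, −20 °C; volatiles removed in vacuo; then 8 (pre-mixed with Me3Al, 1.0 equiv, THF, 0 °C), ZnCl2 (1 equiv), Pd(PPh3)4 (5 mol%), THF, rt → 45 °C; aq. potassium sodium tartrate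
Reagents that add atoms: trimethylaluminium, C[Al](C)C
Why: Zirconium-catalysed syn-methylalumination of the terminal alkyne (Negishi carboalumination, water-accelerated) puts methyl on the internal carbon, and the palladium-catalysed Negishi coupling of the alkenylalane proceeds with retention to give only the E-styrene; both stereocentres are untouched and the OH groups are masked in situ as aluminium alkoxides.

**Step 6**
Reactants: 11 ethyl (2R)-2-{4-[(1S,2R,3E)-1-hydroxy-4-(4-hydroxy-3-methoxyphenyl)-2,3-dimethylbut-3-en-1-yl]-2-methoxyphenoxy}propanoate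
Product: 13 ethyl (2R)-2-{4-[(2S,3R,4R,5R)-5-(4-hydroxy-3-methoxyphenyl)-3,4-dimethyloxolan-2-yl]-2-methoxyphenoxy}propanoate, via p-quinone methide 12 (not isolated)
Conditions: (PhO)2P(O)OH (10 mol%), toluene (0.01 M), 50 °C
Reagents that add atoms: none
Why: Proposed new method: the phosphoric acid protonates the electron-rich 4-hydroxystyrene at C-3 while accepting the phenolic proton, giving the neutral p-quinone methide 12 of lignan biosynthesis, which the C-1 hydroxyl captures by intramolecular oxa-1,6-addition; tautomerization and ring closure are reversible only at the p-hydroxybenzylic ether (the p-alkoxybenzylic C-2 ether should not ionize with this weak acid), so C-4 and C-5 equilibrate to the most stable 3,4-trans-4,5-trans arrangement beside the fixed cis C-2/C-3 pair; closest known reaction types are Brønsted-acid-catalysed generation and 1,6-trapping of p-quinone methides from 4-hydroxystyrenes or 4-hydroxybenzyl alcohols and acid-catalysed hydroalkoxylation of styrenes.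

**Step 7**
Reactants: 13 ethyl (2R)-2-{4-[(2S,3R,4R,5R)-5-(4-hydroxy-3-methoxyphenyl)-3,4-dimethyloxolan-2-yl]-2-methoxyphenoxy}propanoate; 14 methyl (R)-lactate
Product: 15 ethyl (2R)-2-{4-[(2S,3R,4R,5R)-5-(3-methoxy-4-{[(2S)-1-methoxy-1-oxopropan-2-yl]oxy}phenyl)-3,4-dimethyloxolan-2-yl]-2-methoxyphenoxy}propanoate
Conditions: PPh3, DIAD, THF, 0 °C → rt
Reagents that add atoms: none
Why: A second Mitsunobu etherification on the only free OH left inverts the (R)-lactate to the (S)-aryloxy centre of chain 2.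

**Step 8**
Reactants: 15 the diester from step 7; 16 N,O-dimethylhydroxylamine hydrochloride; 17 3,4-dimethoxyphenylmagnesium bromide
Product: 19 (2R)-1-(3,4-dimethoxyphenyl)-2-{4-[(2S,3R,4R,5R)-5-(4-{[(2S)-1-(3,4-dimethoxyphenyl)-1-oxopropan-2-yl]oxy}-3-methoxyphenyl)-3,4-dimethyloxolan-2-yl]-2-methoxyphenoxy}propan-1-one, via bis-Weinreb amide 18 (not isolated)
Conditions: 16 (3.2 equiv), iPrMgCl (6.2 equiv), THF, −20 °C; then 17 (6 equiv), −20 → 0 °C; aq. NH4Cl
Reagents that add atoms: 3,4-dimethoxyphenylmagnesium bromide (the second equivalent of 17, which arylates the second amide), COc1ccc([Mg]Br)cc1OC; N,O-dimethylhydroxylamine hydrochloride (the second equivalent of 16, which is built into 18 and leaves again on arylation), CNOC.Cl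
Why: Each molecule of 15 takes up two equivalents of the magnesium amide and then two equivalents of the aryl Grignard, because both esters are converted in the flask to Weinreb amides and the Weinreb ketone synthesis stops at the chelated tetrahedral intermediates, so no over-addition occurs and the α-aryloxy centres are not enolized at low temperature.

**Step 9**
Reactants: 19 the diketone from step 8
Product: 20 (1R,2R)-1-(3,4-dimethoxyphenyl)-2-{4-[(2S,3R,4R,5R)-5-(4-{[(1S,2S)-1-(3,4-dimethoxyphenyl)-1-hydroxypropan-2-yl]oxy}-3-methoxyphenyl)-3,4-dimethyloxolan-2-yl]-2-methoxyphenoxy}propan-1-ol (target)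
Conditions: borohydride exchange resin (Amberlite IRA-400, BH4− form), MeOH, 0 °C → rt
Reagents that add atoms: none
Why: Non-chelating Felkin–Anh hydride addition, with the aryloxy group anti to the incoming hydride, gives the syn (threo) alcohol in each chain under control of its own α-centre, so the (R)-ketone gives (1R,2R) and the (S)-ketone gives (1S,2S) in the same operation.

**Compound list**
1 | vanillin (4-hydroxy-3-methoxybenzaldehyde) | COc1cc(C=O)ccc1O | starting material
2 | ethyl (S)-lactate | CCOC(=O)[C@H](C)O | starting material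
3 | ethyl (2R)-2-(4-formyl-2-methoxyphenoxy)propanoate | CCOC(=O)[C@@H](C)Oc1ccc(C=O)cc1OC | intermediate
4 | but-3-yn-2-ol (one enantiomer; stereochemistry of 4–6 not shown) | C#CC(C)O | starting material
5 | but-3-yn-2-yl methanesulfonate | C#CC(C)OS(C)(=O)=O | intermediate
6 | tributyl(buta-1,2-dien-1-yl)stannane | CCCC[Sn](CCCC)(CCCC)C=C=CC | intermediate
7 | ethyl (2R)-2-{4-[(1S,2R)-1-hydroxy-2-methylbut-3-yn-1-yl]-2-methoxyphenoxy}propanoate | CCOC(=O)[C@@H](C)Oc1ccc([C@@H](O)[C@H](C)C#C)cc1OC | intermediate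
8 | 4-iodo-2-methoxyphenol | COc1cc(I)ccc1O | starting material
9 | dimethylaluminium 4-iodo-2-methoxyphenoxide | COc1cc(I)ccc1O[Al](C)C | intermediate (not isolated)
10 | ethyl (2R)-2-{4-[(1S,2R,3E)-4-(dimethylalumanyl)-1-[(dimethylalumanyl)oxy]-2,3-dimethylbut-3-en-1-yl]-2-methoxyphenoxy}propanoate | CCOC(=O)[C@@H](C)Oc1ccc([C@@H](O[Al](C)C)[C@H](C)/C(C)=C/[Al](C)C)cc1OC | intermediate (not isolated)
11 | ethyl (2R)-2-{4-[(1S,2R,3E)-1-hydroxy-4-(4-hydroxy-3-methoxyphenyl)-2,3-dimethylbut-3-en-1-yl]-2-methoxyphenoxy}propanoate | CCOC(=O)[C@@H](C)Oc1ccc([C@@H](O)[C@H](C)/C(C)=C/c2ccc(O)c(OC)c2)cc1OC | intermediate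
12 | ethyl (2R)-2-{4-[(1S,2R,3S)-1-hydroxy-4-(3-methoxy-4-oxocyclohexa-2,5-dien-1-ylidene)-2,3-dimethylbutyl]-2-methoxyphenoxy}propanoate (p-quinone methide; its C-3 epimer equilibrates through 11) | CCOC(=O)[C@@H](C)Oc1ccc([C@@H](O)[C@H](C)[C@@H](C)C=C2C=CC(=O)C(OC)=C2)cc1OC | intermediate (not isolated)
13 | ethyl (2R)-2-{4-[(2S,3R,4R,5R)-5-(4-hydroxy-3-methoxyphenyl)-3,4-dimethyloxolan-2-yl]-2-methoxyphenoxy}propanoate | CCOC(=O)[C@@H](C)Oc1ccc([C@H]2O[C@@H](c3ccc(O)c(OC)c3)[C@H](C)[C@H]2C)cc1OC | intermediate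
14 | methyl (R)-lactate | COC(=O)[C@@H](C)O | starting material
15 | ethyl (2R)-2-{4-[(2S,3R,4R,5R)-5-(3-methoxy-4-{[(2S)-1-methoxy-1-oxopropan-2-yl]oxy}phenyl)-3,4-dimethyloxolan-2-yl]-2-methoxyphenoxy}propanoate | CCOC(=O)[C@@H](C)Oc1ccc([C@H]2O[C@@H](c3ccc(O[C@@H](C)C(=O)OC)c(OC)c3)[C@H](C)[C@H]2C)cc1OC | intermediate
16 | N,O-dimethylhydroxylamine hydrochloride | CNOC.Cl | starting material
17 | 3,4-dimethoxyphenylmagnesium bromide | COc1ccc([Mg]Br)cc1OC | starting material
18 | (2R)-N-methoxy-2-{2-methoxy-4-[(2S,3R,4R,5R)-5-(3-methoxy-4-{[(2S)-1-[methoxy(methyl)amino]-1-oxopropan-2-yl]oxy}phenyl)-3,4-dimethyloxolan-2-yl]phenoxy}-N-methylpropanamide | CON(C)C(=O)[C@@H](C)Oc1ccc([C@H]2O[C@@H](c3ccc(O[C@@H](C)C(=O)N(C)OC)c(OC)c3)[C@H](C)[C@H]2C)cc1OC | intermediate (not isolated)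
19 | (2R)-1-(3,4-dimethoxyphenyl)-2-{4-[(2S,3R,4R,5R)-5-(4-{[(2S)-1-(3,4-dimethoxyphenyl)-1-oxopropan-2-yl]oxy}-3-methoxyphenyl)-3,4-dimethyloxolan-2-yl]-2-methoxyphenoxy}propan-1-one | COc1ccc(C(=O)[C@@H](C)Oc2ccc([C@H]3O[C@@H](c4ccc(O[C@@H](C)C(=O)c5ccc(OC)c(OC)c5)c(OC)c4)[C@H](C)[C@H]3C)cc2OC)cc1OC | intermediate
20 | (1R,2R)-1-(3,4-dimethoxyphenyl)-2-{4-[(2S,3R,4R,5R)-5-(4-{[(1S,2S)-1-(3,4-dimethoxyphenyl)-1-hydroxypropan-2-yl]oxy}-3-methoxyphenyl)-3,4-dimethyloxolan-2-yl]-2-methoxyphenoxy}propan-1-ol | COc1ccc([C@@H](O)[C@@H](C)Oc2ccc([C@H]3O[C@@H](c4ccc(O[C@@H](C)[C@@H](O)c5ccc(OC)c(OC)c5)c(OC)c4)[C@H](C)[C@H]3C)cc2OC)cc1OC | target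

**Step count:** 9 steps in total. Longest linear sequence: 8 steps (steps 2–9, from but-3-yn-2-ol); 7 steps from vanillin.

**Three steps most likely to fail**

Step 6 (untested tautomerization and oxa-1,6-addition). The risks are incomplete equilibration at C-4, ionization of the p-alkoxybenzylic carbinol or of the C-2 ether leading to the all-trans isomer, and Friedel–Crafts closure to an aryltetralin. The fallback sets out from 11 and separates the two events. A hydroxyl-directed hydrogenation of 11 ([Rh(nbd)(dppb)]BF4, H2, CH2Cl2) gives ethyl (2R)-2-{4-[(1S,2R,3S)-1-hydroxy-4-(4-hydroxy-3-methoxyphenyl)-2,3-dimethylbutyl]-2-methoxyphenoxy}propanoate F1. The facial sense of that hydrogenation is not secured by precedent and must be checked. Oxidation of the 4-alkylphenol in F1 with Ag2O (CH2Cl2, rt) then generates quinone methide 12 directly, which closes to 13, where the route is rejoined.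

Step 4 (syn:anti ratio of the allenylstannane addition to an electron-rich aryl aldehyde). The fallback sets out from 3 and comes back at 11, replacing steps 2–5. Isoprene and pinacolborane give, by Ni(cod)2/PCy3-catalysed 1,4-hydroboration, (Z)-4,4,5,5-tetramethyl-2-(2-methylbut-2-en-1-yl)-1,3,2-dioxaborolane F2. The regiochemistry of this hydroboration on a 2-substituted diene needs confirming. Allylboration of 3 with F2 under a chiral phosphoric acid (the TRIP enantiomer that delivers the 1S carbinol, toluene, −30 °C) goes through a closed chair transition state to the syn alcohol ethyl (2R)-2-{4-[(1S,2R)-1-hydroxy-2,3-dimethylbut-3-en-1-yl]-2-methoxyphenoxy}propanoate F3. A Heck arylation of F3 with 8 (Pd(OAc)2, Bu4NCl, NaHCO3, DMF, 80 °C) then gives 11. The E and Z styrenes both serve in step 6, but a non-conjugated alkene isomer would be lost.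

Step 5 (ester and two acidic OH groups in a one-pot alane coupling). The fallback sets out from 7 and comes back at 11. After the same methylalumination, the alane is quenched with I2 (THF, −30 °C) to give the isolable vinyl iodide ethyl (2R)-2-{4-[(1S,2R,3E)-1-hydroxy-4-iodo-2,3-dimethylbut-3-en-1-yl]-2-methoxyphenoxy}propanoate F4. A Suzuki–Miyaura coupling of F4 with commercial 2-methoxy-4-(4,4,5,5-tetramethyl-1,3,2-dioxaborolan-2-yl)phenol (Pd(dppf)Cl2, K3PO4, dioxane/H2O, 60 °C) tolerates the free phenol and gives 11.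

**Further compounds**
F1 | step 6 | ethyl (2R)-2-{4-[(1S,2R,3S)-1-hydroxy-4-(4-hydroxy-3-methoxyphenyl)-2,3-dimethylbutyl]-2-methoxyphenoxy}propanoate | CCOC(=O)[C@@H](C)Oc1ccc([C@@H](O)[C@H](C)[C@@H](C)Cc2ccc(O)c(OC)c2)cc1OC
F2 | step 4 | (Z)-4,4,5,5-tetramethyl-2-(2-methylbut-2-en-1-yl)-1,3,2-dioxaborolane | C/C=C(/C)CB1OC(C)(C)C(C)(C)O1
F3 | step 4 | ethyl (2R)-2-{4-[(1S,2R)-1-hydroxy-2,3-dimethylbut-3-en-1-yl]-2-methoxyphenoxy}propanoate | CCOC(=O)[C@@H](C)Oc1ccc([C@@H](O)[C@H](C)C(C)=C)cc1OC
F4 | step 5 | ethyl (2R)-2-{4-[(1S,2R,3E)-1-hydroxy-4-iodo-2,3-dimethylbut-3-en-1-yl]-2-methoxyphenoxy}propanoate | CCOC(=O)[C@@H](C)Oc1ccc([C@@H](O)[C@H](C)/C(C)=C/I)cc1OC
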